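**Assumption:** the target is exactly the SMILES given (a 10-membered carbocycle with an E-trisubstituted C9=C10 alkene, a cis-ring 3,4-epoxide carrying C15 as CHO, and 6,8-diacetate). Chiral catalyst and enzyme enantiomers are taken to be available in the sense needed, and precedent for propionate enolsilanes and simple enones is assumed to extend to the isovalerate enolsilane and the macrocyclic enone. Germacrane numbering is used throughout: ring C1–C10, C14 = Me on C10, C15 = CHO on C4, iPr on C7.

## Retrosynthesis
1. Target ← oxidation of C15–OH ← 6,8-diacetate ← C8 carbinol set by ketoreductase reduction of the macrocyclic enone ← C8 alcohol from the intramolecular Ni/Cr Nozaki–Hiyama–Kishi (NHK) closure of an (E)-vinyl iodide onto the C8 aldehyde. This closure forms the 10-membered ring last.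
2. The acyclic NHK precursor carries a Sharpless epoxide made from an (E)-2-alkylallylic alcohol. That alcohol comes from DIBAL opening of an α-alkylidene lactone formed by Horner–Wadsworth–Emmons (HWE) olefination of an α-phosphonolactone with iodo-aldehyde **3**.
3. The α-phosphonolactone arises from opening a terminal epoxide with phosphonoacetate. That epoxide derives from the syn aldol (C6/C7) of an isovalerate thioester enolsilane with BnOCH2CHO, set by a Cu(II)–box catalyst.
4. Rings formed in order: temporary epoxide (C5–C6), then temporary γ-lactone, then the Sharpless 3,4-epoxide, then the 10-membered carbocycle.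

## Forward route

**Step 1**
Reactants: **1** 4-pentyn-1-ol
Product: **2** (E)-5-iodo-4-methylpent-4-en-1-ol
Conditions: Me3Al, Cp2ZrCl2 (10 mol %), ClCH2CH2Cl, 0 °C→rt; then I2, THF, –30 °C
Reagents that add atoms: Me3Al (C[Al](C)C) gives the methyl; I2 (II) gives the iodide.
Why: Negishi Zr-catalysed carboalumination adds Me and Al syn across the terminal alkyne, and iodinolysis retains geometry. This sets the E-trisubstituted vinyl iodide (I cis to Me, trans to C1) that becomes the C9=C10 alkene.

**Step 2**
Reactants: **2**
Product: **3** (E)-5-iodo-4-methylpent-4-enal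
Conditions: TEMPO (10 mol %), PhI(OAc)2, CH2Cl2, rt
Reagents that add atoms: none
Why: TEMPO/BAIB oxidation takes the primary alcohol to the aldehyde without touching the vinyl iodide or over-oxidising.

**Step 3**
Reactants: **4** isovaleryl chloride; **5** 2-methylpropane-2-thiol
Product: **6** S-tert-butyl 3-methylbutanethioate
Conditions: pyridine, CH2Cl2, 0 °C→rt
Reagents that add atoms: none beyond the numbered reactants
Why: Simple thioacylation provides the C7/C8/iPr unit as an α-branched thioester.

**Step 4**
Reactants: **6**
Product: **7** S-tert-butyl O-trimethylsilyl ketene acetal of **6**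
Conditions: LDA, THF, –78 °C; then TMSCl, –78→0 °C; used crude
Reagents that add atoms: TMSCl (C[Si](C)(C)Cl)
Why: Kinetic deprotonation and O-silylation give the enolsilane needed for the Mukaiyama aldol.

**Step 5**
Reactants: **7**; **8** benzyloxyacetaldehyde
Product: **9** S-tert-butyl (2S,3S)-4-(benzyloxy)-3-hydroxy-2-isopropylbutanethioate (syn aldol)
Conditions: [Cu(t-Bu-box)](SbF6)2 (10 mol %), CH2Cl2, –78 °C; then 1 M HCl, THF, 0 °C
Reagents that add atoms: none (the TMS group is removed on workup)
Why: This is a catalytic asymmetric Mukaiyama aldol and it sets the first stereocenters, C6 and C7. Bidentate chelation of the α-benzyloxy aldehyde to the chiral Cu(II)–box fixes the aldehyde face. An open synclinal transition state gives the syn adduct, (2S,3S) as drawn. The ligand enantiomer is chosen to give this isomer.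

**Step 6**
Reactants: **9**
Product: **10** (2R,3S)-4-(benzyloxy)-2-isopropylbutane-1,3-diol
Conditions: LiBH4, THF, 0 °C→rt
Reagents that add atoms: none (hydride only)
Why: LiBH4 reduces the thioester to the primary alcohol (C8). Once C7 is no longer α to a carbonyl it cannot epimerise, and no stereocenter is touched.

**Step 7**
Reactants: **10**
Product: **11** the C8 primary TBS ether of **10**
Conditions: TBSCl (1.05 equiv), imidazole, CH2Cl2, 0 °C
Reagents that add atoms: TBSCl (CC(C)(C)[Si](C)(C)Cl)
Why: The accessible primary C8–OH is silylated in preference to the secondary C6–OH.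

**Step 8**
Reactants: **11**
Product: **12** (2S,3R)-4-(TBSO)-3-isopropylbutane-1,2-diol
Conditions: H2 (1 atm), Pd(OH)2/C, EtOAc, rt
Reagents that add atoms: none
Why: Hydrogenolysis removes the benzyl ether. No alkene, halide or sulfur is present at this stage, and the TBS ether survives.

**Step 9**
Reactants: **12**
Product: **13** tert-butyl(dimethyl){(2R)-3-methyl-2-[(2S)-oxiran-2-yl]butoxy}silane
Conditions: TsCl (1.05 equiv), pyridine, CH2Cl2, 0 °C; then K2CO3, MeOH, rt (one pot)
Reagents that add atoms: none (the tosyl group is lost in the ring closure)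
Why: Selective tosylation of the primary C5–OH is followed by intramolecular 3-exo-tet closure by the C6 alkoxide. The C6–O bond is never broken, so C6 keeps its configuration.

**Step 10**
Reactants: **13**; **14** triethyl phosphonoacetate
Product: **15** α-diethylphosphono-γ-butyrolactone (C15 carbonyl, C4 α-carbon, C5 CH2, C6–O)
Conditions: NaH (2.2 equiv), THF, 0 °C; then **13**, 65 °C
Reagents that add atoms: none beyond the numbered reactants
Why: The stabilised phosphonoacetate anion opens the terminal epoxide at the unhindered CH2 (C5). The resulting C6 alkoxide lactonises 5-exo with loss of EtOH. C6 is untouched and the C4 epimers are irrelevant, since C4 becomes sp2 next.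

**Step 11**
Reactants: **15**; **3**
Product: **16** (3E)-α-alkylidene lactone, with C2 cis to C5 and the vinyl iodide E
Conditions: NaH, THF, 0 °C, then **3**, 0 °C→rt (or LiCl, DBU, MeCN)
Reagents that add atoms: none beyond the numbered reactants
Why: HWE olefination is E-selective. The alkyl chain (C2) ends up trans to the lactone carbonyl, which is the C3=C4 geometry needed for the cis-ring epoxide. The minor Z isomer is removed by chromatography.

**Step 12**
Reactants: **16**
Product: **17** allylic diol HOCH2(C15)–C4(=C3H…)–C5H2–C6H(OH)–C7H(iPr)–C8H2OTBS, E-alkene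
Conditions: DIBAL-H (4 equiv), CH2Cl2, –78→0 °C
Reagents that add atoms: none (hydride only)
Why: Complete 1,2-reduction of the lactone releases C15–OH as an (E)-2-alkylallylic alcohol and C6–OH. The vinyl iodide and TBS ether are untouched.

**Step 13**
Reactants: **17**
Product: **18** epoxy alcohol (3R,4R; 2,3-epoxy alcohol numbering)
Conditions: Ti(OiPr)4 (10 mol %), D-(–)-DIPT (12 mol %), TBHP, 4 Å MS, CH2Cl2, –20 °C
Reagents that add atoms: tert-butyl hydroperoxide (CC(C)(C)OO), which supplies the epoxide oxygen
Why: Sharpless asymmetric epoxidation of the E-allylic alcohol is reagent-controlled, so the remote C6 and C7 stereocenters have little influence. It sets C3 and C4, with C2 and C5 cis on the oxirane. The trisubstituted vinyl iodide is not allylic to a hydroxyl and is untouched.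

**Step 14**
Reactants: **18**
Product: **19** C15 TIPS ether of **18**
Conditions: TIPSCl, imidazole, DMF, rt
Reagents that add atoms: TIPSCl (CC(C)[Si](Cl)(C(C)C)C(C)C)
Why: The primary C15–OH is silylated selectively over the hindered secondary C6–OH. TIPS is chosen to survive the later selective removal of the C8 TBS group.

**Step 15**
Reactants: **19**
Product: **20** C6 acetate
Conditions: Ac2O, pyridine, DMAP (cat.), CH2Cl2, 0 °C→rt
Reagents that add atoms: Ac2O (CC(=O)OC(C)=O)
Why: Acylation installs the final C6 acetate, with retention at C6.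

**Step 16**
Reactants: **20**
Product: **21** C8 primary alcohol
Conditions: HF·pyridine, pyridine, THF, 0 °C
Reagents that add atoms: none
Why: The primary TBS group is cleaved selectively. The pyridine buffer protects the epoxide, and the TIPS ether and acetate survive. The product is oxidised at once in Step 17 to avoid 1,3-acyl migration.

**Step 17**
Reactants: **21**
Product: **22** C8 aldehyde (β-acetoxy, α-isopropyl)
Conditions: Dess–Martin periodinane, NaHCO3, CH2Cl2, 0 °C
Reagents that add atoms: none
Why: Buffered DMP oxidises under mild, non-basic conditions, which limits α-epimerisation at C7 and β-elimination of AcOH. The crude aldehyde is used immediately.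

**Step 18**
Reactants: **22**
Product: **23** 10-membered macrocycle with C8–OH (C8 configuration not controlled)
Conditions: CrCl2 (10 equiv), NiCl2 (5 mol %), DMSO, rt, 2 mM (syringe-pump addition over 10 h)
Reagents that add atoms: none
Why: Intramolecular Nozaki–Hiyama–Kishi coupling forms C8–C9 with retention of the E-vinyl geometry, closing the E-cyclodecene. The cis-ring epoxide pre-organises the chain. Both C8 epimers are carried into Steps 19–20, so the diastereomer ratio does not matter.

**Step 19**
Reactants: **23**
Product: **24** macrocyclic enone (C8 ketone)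
Conditions: Dess–Martin periodinane, NaHCO3, CH2Cl2, 0 °C
Reagents that add atoms: none
Why: Oxidation removes the C8 stereochemical ambiguity so that a single enzymatic reduction sets it.

**Step 20**
Reactants: **24**
Product: **25** (8R)-C8 allylic alcohol (the enone reduced to the alcohol)
Conditions: isolated ketoreductase (KRED, NADPH-dependent oxidoreductase; panel hit giving the R-carbinol), NADP+ (cat.), D-glucose, glucose dehydrogenase, KPi pH 7, 20 % DMSO, 30 °C
Reagents that add atoms: none
Why: Enzymatic hydride transfer to one face of the C8 ketone sets the (R)-carbinol under catalyst control, independent of the NHK ratio. Purified enzyme is used to avoid esterase cleavage of the acetate.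

**Step 21**
Reactants: **25**
Product: **26** 6,8-diacetate, C15–OTIPS
Conditions: Ac2O, pyridine, DMAP, CH2Cl2, rt
Reagents that add atoms: Ac2O (CC(=O)OC(C)=O)
Why: Acetylation of the allylic C8–OH proceeds with retention.

**Step 22**
Reactants: **26**
Product: **27** C15 primary alcohol (diacetate retained)
Conditions: HF·pyridine, pyridine, THF, 0 °C→rt
Reagents that add atoms: none
Why: Acid-buffered fluoride removes the primary TIPS ether. Basic TBAF is avoided so the acetates do not migrate or cleave.

**Step 23**
Reactants: **27**
Product: **28** target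
Conditions: Dess–Martin periodinane, NaHCO3, CH2Cl2, 0 °C
Reagents that add atoms: none
Why: Mild oxidation converts the hindered primary alcohol to the α-epoxy aldehyde. The configuration of C4 is unchanged.

## Compound list
1 | 4-pentyn-1-ol | C#CCCO | starting material
2 | (E)-5-iodo-4-methylpent-4-en-1-ol | OCCC/C(C)=C/I | intermediate
3 | (E)-5-iodo-4-methylpent-4-enal | O=CCC/C(C)=C/I | intermediate
4 | isovaleryl chloride | CC(C)CC(=O)Cl | starting material
5 | 2-methylpropane-2-thiol | CC(C)(C)S | starting material
6 | S-tert-butyl 3-methylbutanethioate | CC(C)CC(=O)SC(C)(C)C | intermediate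
7 | TMS ketene acetal of 6 | CC(C)C=C(O[Si](C)(C)C)SC(C)(C)C | intermediate
8 | benzyloxyacetaldehyde | O=CCOCc1ccccc1 | starting material
9 | syn aldol thioester (2S,3S) | c1ccccc1COC[C@@H](O)[C@H](C(C)C)C(=O)SC(C)(C)C | intermediate
10 | (2R,3S)-4-(benzyloxy)-2-isopropylbutane-1,3-diol | c1ccccc1COC[C@@H](O)[C@H](C(C)C)CO | intermediate
11 | C8 TBS ether of 10 | c1ccccc1COC[C@@H](O)[C@H](C(C)C)CO[Si](C)(C)C(C)(C)C | intermediate
12 | (2S,3R)-4-(TBSO)-3-isopropylbutane-1,2-diol | OC[C@@H](O)[C@H](C(C)C)CO[Si](C)(C)C(C)(C)C | intermediate
13 | terminal epoxide (2S-oxiranyl, 2R-butoxy TBS ether) | C1O[C@H]1[C@H](C(C)C)CO[Si](C)(C)C(C)(C)C | intermediate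
14 | triethyl phosphonoacetate | CCOC(=O)CP(=O)(OCC)OCC | starting material
15 | α-phosphono-γ-lactone | O=C1O[C@@H]([C@H](C(C)C)CO[Si](C)(C)C(C)(C)C)CC1P(=O)(OCC)OCC | intermediate
16 | (3E)-α-alkylidene lactone | O=C1O[C@@H]([C@H](C(C)C)CO[Si](C)(C)C(C)(C)C)C/C1=C\CC/C(C)=C/I | intermediate
17 | allylic diol (E) | OC/C(C[C@@H](O)[C@H](C(C)C)CO[Si](C)(C)C(C)(C)C)=C/CC/C(C)=C/I | intermediate
18 | epoxy alcohol | OC[C@@]1(C[C@@H](O)[C@H](C(C)C)CO[Si](C)(C)C(C)(C)C)O[C@@H]1CC/C(C)=C/I | intermediate
19 | C15 TIPS ether | CC(C)[Si](C(C)C)(C(C)C)OC[C@@]1(C[C@@H](O)[C@H](C(C)C)CO[Si](C)(C)C(C)(C)C)O[C@@H]1CC/C(C)=C/I | intermediate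
20 | C6 acetate | CC(C)[Si](C(C)C)(C(C)C)OC[C@@]1(C[C@@H](OC(C)=O)[C@H](C(C)C)CO[Si](C)(C)C(C)(C)C)O[C@@H]1CC/C(C)=C/I | intermediate
21 | C8 primary alcohol | CC(C)[Si](C(C)C)(C(C)C)OC[C@@]1(C[C@@H](OC(C)=O)[C@H](C(C)C)CO)O[C@@H]1CC/C(C)=C/I | intermediate
22 | C8 aldehyde | CC(C)[Si](C(C)C)(C(C)C)OC[C@@]1(C[C@@H](OC(C)=O)[C@H](C(C)C)C=O)O[C@@H]1CC/C(C)=C/I | intermediate
23 | macrocycle, C8 epimers | OC1/C=C(\C)CC[C@H]2O[C@@]2(CO[Si](C(C)C)(C(C)C)C(C)C)C[C@@H](OC(C)=O)[C@@H]1C(C)C | intermediate
24 | macrocyclic enone | O=C1/C=C(\C)CC[C@H]2O[C@@]2(CO[Si](C(C)C)(C(C)C)C(C)C)C[C@@H](OC(C)=O)[C@@H]1C(C)C | intermediate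
25 | (8R) allylic alcohol | O[C@@H]1/C=C(\C)CC[C@H]2O[C@@]2(CO[Si](C(C)C)(C(C)C)C(C)C)C[C@@H](OC(C)=O)[C@@H]1C(C)C | intermediate
26 | 6,8-diacetate, C15–OTIPS | CC(=O)O[C@@H]1/C=C(\C)CC[C@H]2O[C@@]2(CO[Si](C(C)C)(C(C)C)C(C)C)C[C@@H](OC(C)=O)[C@@H]1C(C)C | intermediate
27 | C15 primary alcohol | CC(=O)O[C@@H]1/C=C(\C)CC[C@H]2O[C@@]2(CO)C[C@@H](OC(C)=O)[C@@H]1C(C)C | intermediate
28 | target | CC(=O)O[C@@H]1/C=C(\C)CC[C@H]2O[C@@]2(C=O)C[C@@H](OC(C)=O)[C@@H]1C(C)C | target

## Totals
- Total steps: 23.
- Longest linear sequence: 21 steps (4 → 6 → 7 → 9 → … → 28). The iodo-aldehyde branch (Steps 1–2) joins at Step 11.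

## Three steps most likely to fail, with fallbacks
1. **Step 18, NHK closure to the E-cyclodecene.** Ring strain and dimerisation may compete at 10 members.
   - Fallback: replace the C8–C9 disconnection with ring-closing metathesis at C9=C10. This uses a C8 vinyl carbinol, whose stereocenter is set by KRED reduction of the acyclic vinyl ketone, and a 1,1-disubstituted alkene at C10, with Hoveyda–Grubbs II at high dilution and separation of E/Z isomers.
2. **Step 20, KRED reduction of the bulky macrocyclic enone.** Activity or selectivity may be poor.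
   - Fallback: drop Steps 19–20 and use the NHK alcohol directly. Any undesired C8 epimer is inverted by Mitsunobu reaction (p-nitrobenzoic acid, DIAD, PPh3), then methanolysis.
3. **Step 5, Cu–box aldol with the α-isopropyl enolsilane.** The syn selectivity and ee may fall below those seen with propionate enolsilanes.
   - Fallback: add (Z)-4-methylpent-2-enyl-Bpin to BnOCH2CHO under chiral phosphoric acid catalysis to give the syn homoallylic alcohol. Then protect C6 as its TBS ether, ozonolyse the vinyl group to the C8 aldehyde, and reduce it to the C8 alcohol, which rejoins the route at compound **11**.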